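**Strategy.** The tetrahydrofuran ring is cut at C2–C3, the bond that links the benzylic ring carbon next to oxygen (C2) with C3, whose methyl group is traced back to an aldehyde. A 2-aryl-4,5-dihydro-1,3-dioxepine delivers exactly this array: Lewis-acid ionisation of its acetal gives a benzylic oxocarbenium ion tethered through the ring oxygen to an aldehyde enol. In one operation the seven-membered vinyl acetal should contract to the tetrahydrofuran, form C2–C3 and set C2 and C3 trans,trans under thermodynamic control, while the cis C4/C5 pair is brought in intact. The precursor is the benzyl-protected, 4,5-cis 2,4-diaryl-5-methyl-4,5-dihydro-1,3-dioxepine, assembled from syringaldehyde, benzyl bromide and methyl propiolate.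

Key step: step 7

Ar = 4-(benzyloxy)-3,5-dimethoxyphenyl. Tetrahydrofuran locants: O1, C2 (aryl carbon made in the key step), C3, C4, C5. Dioxepine locants: O1, C2 (acetal), O3, C4 (aryl), C5 (methyl), C6, C7.

Assumption: the (R)-BINOL/Ti(OiPr)4 alkynylzinc system is taken to add to the Re face of the aromatic aldehyde, the mirror image of the Si-face addition expected for the (S)-ligand; the antipodal ligand is equally available should Mosher analysis of the carbinol show the opposite sense.

Step 1
Reactants: 1 syringaldehyde; 2 benzyl bromide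
Product: 3 4-(benzyloxy)-3,5-dimethoxybenzaldehyde
Conditions: K2CO3, DMF, 60 °C
Reagents that add atoms: none
Why: Williamson O-alkylation of the phenoxide (SN2 on the benzylic bromide) masks the acidic phenol as a benzyl ether that should survive every later step and leave by hydrogenolysis at the end, no stereocentre being formed.

Step 2
Reactants: 3 4-(benzyloxy)-3,5-dimethoxybenzaldehyde; 4 methyl propiolate
Product: 6 methyl (4S)-4-Ar-4-hydroxybut-2-ynoate, via alkynylzinc reagent 5 (not isolated)
Conditions: 4, Et2Zn, HMPA, (R)-BINOL (40 mol%), CH2Cl2, rt; Ti(OiPr)4 (1 equiv); then 3, rt; NH4Cl aq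
Reagents that add atoms: none
Why: Enantioselective alkynylzinc addition to an aromatic aldehyde, catalysed by the complex formed from (R)-BINOL and Ti(OiPr)4, should deliver zinc acetylide 5 to the Re face of the bound aldehyde and so create the carbinol centre (later tetrahydrofuran C5) as S, electron-rich benzaldehydes being standard substrates for this reaction type.

Step 3
Reactants: 6 methyl (4S)-4-Ar-4-hydroxybut-2-ynoate
Product: 8 (5R)-5-Ar-4-methylfuran-2(5H)-one, via hydroxy enoate 7 (not isolated)
Conditions: Me2CuLi (2.5 equiv, from MeLi and CuI), THF, −78 °C; NH4Cl aq at −78 °C; then PPTS (cat.), CH2Cl2, rt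
Reagents that add atoms: lithium dimethylcuprate, [Li+].C[Cu-]C
Why: Cuprate conjugate addition to the ynoate is a syn-carbometalation that places the methyl group on the carbon next to the carbinol and, after cold protonation, leaves hydroxyl and ester cis on Z-alkene 7 so that they lactonise under mild acid, the carbinol centre being untouched (S becomes R only through the priority change) and never exposed to base as the butenolide.

Step 4
Reactants: 8 (5R)-5-Ar-4-methylfuran-2(5H)-one
Product: 10 (1R,2Z)-1-Ar-2-methylbut-2-ene-1,4-diol, via lactol 9 (not isolated)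
Conditions: i-Bu2AlH (4 equiv), CH2Cl2, −78 → 0 °C; aq. potassium sodium tartrate
Reagents that add atoms: none
Why: 1,2-Reduction of the unsaturated lactone with excess i-Bu2AlH should run through lactol 9 to the ene-diol, the ring double bond being carried over as the Z geometry that a seven-membered acetal requires, while the non-acidic tartrate work-up keeps the lactol from dehydrating to a furan and leaves the carbinol centre intact.

Step 5
Reactants: 10 (1R,2Z)-1-Ar-2-methylbut-2-ene-1,4-diol; 3 4-(benzyloxy)-3,5-dimethoxybenzaldehyde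
Product: 12 (2R,4R)-2,4-di-Ar-5-methyl-4,7-dihydro-1,3-dioxepine (2,4-cis major; C2 epimer carried along), via dimethyl acetal 11 (not isolated)
Conditions: 3, HC(OMe)3, p-TsOH·H2O (cat.), MeOH, rt; Et3N, concentrate; then 10, PPTS (cat.), benzene, 45 °C, 200 mbar
Reagents that add atoms: none
Why: Transacetalisation of the preformed dimethyl acetal 11 under weakly acidic PPTS catalysis with removal of methanol should close the 1,3-dioxepine ring on the Z-ene-1,4-diol without the strong acid that could ionise the benzylic, allylic carbinol, and the new acetal centre C2 forms reversibly, mainly cis to the C4 aryl group (both pseudo-equatorial), its configuration being of no consequence because step 7 erases it.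

Step 6
Reactants: 12 (2R,4R)-2,4-di-Ar-5-methyl-4,7-dihydro-1,3-dioxepine
Product: 13 (2R,4R,5S)-2,4-di-Ar-5-methyl-4,5-dihydro-1,3-dioxepine (2,4-cis; 4,5-cis)
Conditions: RuHCl(CO)(PPh3)3 (5 mol%), toluene, 80 °C
Reagents that add atoms: none
Why: Hydride addition and β-hydride elimination at ruthenium should move the C5=C6 bond to C6=C7 (allyl ether to enol ether isomerisation, known for 5-methyl-4,7-dihydro-1,3-dioxepines and driven by conjugation to oxygen), the trisubstituted alkene being approached on the face away from the neighbouring C4 aryl group so that hydrogen enters C5 anti to it and the C5 methyl group ends up cis to that aryl group.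

Step 7
Reactants: 13 (2R,4R,5S)-2,4-di-Ar-5-methyl-4,5-dihydro-1,3-dioxepine
Product: 15 (2S,3S,4S,5R)-2,5-di-Ar-4-methyltetrahydrofuran-3-carbaldehyde, via silyl enol ether oxocarbenium triflate 14 (not isolated)
Conditions: TMSOTf (0.2 equiv), CH2Cl2, −78 → −20 °C; Et3N quench
Reagents that add atoms: none
Why: Silylation of the enol-ether oxygen O1 (dioxepine locants) breaks the C2–O1 acetal bond and leaves the benzylic oxocarbenium ion C2=O3+ tied through O3, C4 and C5 to the silyl enol ether in 14, whose carbon C6 then adds to C2 with release of the silyl cation (intramolecular Mukaiyama-type aldol), so the Lewis acid is needed only in substoichiometric amount. The closest known reaction type is the Lewis-acid ring contraction of 4,5-dihydro-1,3-dioxepines to 2-substituted tetrahydrofuran-3-carbaldehydes. The five-membered ring closes in a 5-(enolexo)-endo-trig mode (enol carbon–carbon double bond exocyclic, oxocarbenium carbon–oxygen double bond endocyclic to the ring being made), a closure that this precedent shows to be easy for oxocarbenium electrophiles. The new centres C2 and C3 of the tetrahydrofuran are set under thermodynamic control: the C–C bond formation is reversible under the Lewis acid and the aldehyde is enolisable, so on warming the mixture should drain into the isomer with the formyl group trans to both the C2 aryl and the C4 methyl group, every other C2/C3 combination putting a second pair of neighbouring substituents on the same face. The former dioxepine C4 and C5 are spectators and become C5 and C4 of the tetrahydrofuran with their cis relationship intact. The step needs ionisation at the acetal carbon and not at the benzylic C4–O3 ether bond, which the much greater stability of the alkoxy-stabilised cation, the low temperature, the substoichiometric acid and the twisted, weakly donating para-benzyloxy group should secure.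

Step 8
Reactants: 15 (2S,3S,4S,5R)-2,5-di-Ar-4-methyltetrahydrofuran-3-carbaldehyde
Product: 16 [(2S,3R,4S,5R)-2,5-di-Ar-4-methyltetrahydrofuran-3-yl]methanol
Conditions: NaBH4, MeOH/THF, 0 °C
Reagents that add atoms: none
Why: Borohydride 1,2-reduction of the aldehyde to the primary alcohol is chemoselective (aryl and benzyl ethers and the ring ether are inert) and touches no stereocentre, the C3 descriptor changing from S to R by priority only.

Step 9
Reactants: 16 [(2S,3R,4S,5R)-2,5-di-Ar-4-methyltetrahydrofuran-3-yl]methanol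
Product: 17 [(2S,3R,4S,5R)-2,5-di-Ar-4-methyltetrahydrofuran-3-yl]methyl methanesulfonate
Conditions: MsCl, Et3N, CH2Cl2, 0 °C
Reagents that add atoms: methanesulfonyl chloride, CS(=O)(=O)Cl
Why: O-Sulfonylation of the unhindered primary alcohol turns the hydroxyl into a leaving group under basic conditions that leave the ring stereocentres untouched.

Step 10
Reactants: 17 [(2S,3R,4S,5R)-2,5-di-Ar-4-methyltetrahydrofuran-3-yl]methyl methanesulfonate
Product: 18 (2S,3S,4S,5R)-2,5-di-Ar-3,4-dimethyltetrahydrofuran
Conditions: LiEt3BH, THF, 0 °C → rt; NaOH/H2O2 work-up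
Reagents that add atoms: none
Why: SN2 displacement of the primary mesylate by the strong hydride donor LiEt3BH (reductive deoxygenation of a sulfonate) should convert CH2OMs into the C3 methyl group, the ethers being inert and no stereocentre being involved.

Step 11
Reactants: 18 (2S,3S,4S,5R)-2,5-di-Ar-3,4-dimethyltetrahydrofuran
Product: 19 4,4'-[(2S,3S,4S,5R)-3,4-dimethyltetrahydrofuran-2,5-diyl]bis(2,6-dimethoxyphenol) (CNP0217414.2)
Conditions: H2 (1 atm), 10% Pd/C, EtOAc/MeOH, rt, short reaction time
Reagents that add atoms: none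
Why: Palladium-catalysed hydrogenolysis should cleave the two aryl benzyl ethers much faster than the dialkyl-type benzylic C–O bonds of the tetrahydrofuran at atmospheric pressure, freeing both phenols without touching a stereocentre.

**Compound list**

1 | syringaldehyde (4-hydroxy-3,5-dimethoxybenzaldehyde) | COc1cc(C=O)cc(OC)c1O | starting material
2 | benzyl bromide | BrCc1ccccc1 | starting material
3 | 4-(benzyloxy)-3,5-dimethoxybenzaldehyde | COc1cc(C=O)cc(OC)c1OCc1ccccc1 | intermediate
4 | methyl propiolate (methyl prop-2-ynoate) | COC(=O)C#C | starting material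
5 | ethyl(3-methoxy-3-oxoprop-1-yn-1-yl)zinc | CC[Zn]C#CC(=O)OC | intermediate (not isolated)
6 | methyl (4S)-4-[4-(benzyloxy)-3,5-dimethoxyphenyl]-4-hydroxybut-2-ynoate | COC(=O)C#C[C@@H](O)c1cc(OC)c(OCc2ccccc2)c(OC)c1 | intermediate
7 | methyl (2Z,4R)-4-[4-(benzyloxy)-3,5-dimethoxyphenyl]-4-hydroxy-3-methylbut-2-enoate | COC(=O)/C=C(/C)[C@@H](O)c1cc(OC)c(OCc2ccccc2)c(OC)c1 | intermediate (not isolated)
8 | (5R)-5-[4-(benzyloxy)-3,5-dimethoxyphenyl]-4-methylfuran-2(5H)-one | O=C1C=C(C)[C@H](c2cc(OC)c(OCc3ccccc3)c(OC)c2)O1 | intermediate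
9 | (5R)-5-[4-(benzyloxy)-3,5-dimethoxyphenyl]-4-methyl-2,5-dihydrofuran-2-ol (anomer mixture, present as its aluminium alkoxide) | OC1C=C(C)[C@H](c2cc(OC)c(OCc3ccccc3)c(OC)c2)O1 | intermediate (not isolated)
10 | (1R,2Z)-1-[4-(benzyloxy)-3,5-dimethoxyphenyl]-2-methylbut-2-ene-1,4-diol | OC/C=C(/C)[C@@H](O)c1cc(OC)c(OCc2ccccc2)c(OC)c1 | intermediate
11 | 2-(benzyloxy)-5-(dimethoxymethyl)-1,3-dimethoxybenzene | COc1cc(C(OC)OC)cc(OC)c1OCc1ccccc1 | intermediate (not isolated)
12 | (2R,4R)-2,4-bis[4-(benzyloxy)-3,5-dimethoxyphenyl]-5-methyl-4,7-dihydro-1,3-dioxepine (2,4-cis isomer shown) | COc1cc([C@@H]2OCC=C(C)[C@H](c3cc(OC)c(OCc4ccccc4)c(OC)c3)O2)cc(OC)c1OCc1ccccc1 | intermediate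
13 | (2R,4R,5S)-2,4-bis[4-(benzyloxy)-3,5-dimethoxyphenyl]-5-methyl-4,5-dihydro-1,3-dioxepine (2,4-cis, 4,5-cis) | COc1cc([C@@H]2OC=C[C@H](C)[C@H](c3cc(OC)c(OCc4ccccc4)c(OC)c3)O2)cc(OC)c1OCc1ccccc1 | intermediate
14 | (E)-[4-(benzyloxy)-3,5-dimethoxybenzylidene]{(1R,2S,3Z)-1-[4-(benzyloxy)-3,5-dimethoxyphenyl]-2-methyl-4-[(trimethylsilyl)oxy]but-3-en-1-yl}oxonium triflate | C[Si](C)(C)O/C=C\[C@H](C)[C@H](c1cc(OC)c(OCc2ccccc2)c(OC)c1)/[O+]=C/c1cc(OC)c(OCc2ccccc2)c(OC)c1.[O-]S(=O)(=O)C(F)(F)F | intermediate (not isolated)
15 | (2S,3S,4S,5R)-2,5-bis[4-(benzyloxy)-3,5-dimethoxyphenyl]-4-methyltetrahydrofuran-3-carbaldehyde | COc1cc([C@H]2O[C@@H](c3cc(OC)c(OCc4ccccc4)c(OC)c3)[C@@H](C)[C@@H]2C=O)cc(OC)c1OCc1ccccc1 | intermediate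
16 | [(2S,3R,4S,5R)-2,5-bis[4-(benzyloxy)-3,5-dimethoxyphenyl]-4-methyltetrahydrofuran-3-yl]methanol | COc1cc([C@H]2O[C@@H](c3cc(OC)c(OCc4ccccc4)c(OC)c3)[C@@H](C)[C@@H]2CO)cc(OC)c1OCc1ccccc1 | intermediate
17 | [(2S,3R,4S,5R)-2,5-bis[4-(benzyloxy)-3,5-dimethoxyphenyl]-4-methyltetrahydrofuran-3-yl]methyl methanesulfonate | COc1cc([C@H]2O[C@@H](c3cc(OC)c(OCc4ccccc4)c(OC)c3)[C@@H](C)[C@@H]2COS(C)(=O)=O)cc(OC)c1OCc1ccccc1 | intermediate
18 | (2S,3S,4S,5R)-2,5-bis[4-(benzyloxy)-3,5-dimethoxyphenyl]-3,4-dimethyltetrahydrofuran | COc1cc([C@H]2O[C@@H](c3cc(OC)c(OCc4ccccc4)c(OC)c3)[C@@H](C)[C@@H]2C)cc(OC)c1OCc1ccccc1 | intermediate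
19 | 4,4'-[(2S,3S,4S,5R)-3,4-dimethyltetrahydrofuran-2,5-diyl]bis(2,6-dimethoxyphenol) (2,3-trans, 3,4-trans, 4,5-cis) | COc1cc([C@H]2O[C@@H](c3cc(OC)c(O)c(OC)c3)[C@@H](C)[C@@H]2C)cc(OC)c1O | target

**Totals.** Total step count: 11. Longest linear sequence: 11 steps (1 to 19; aldehyde 3 from step 1 re-enters at step 5).

**Steps most likely to fail**

Step 7. The contraction may stop at a kinetic mixture because equilibration at C2/C3 is incomplete, or the acid may ionise the benzylic C5–O bond and scramble the cis C4/C5 pair. The fallback uses known lactone chemistry; it sets out from 8 and returns at 18.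
- Conjugate reduction of 8 with NaBH4/NiCl2·6H2O in MeOH, hydrogen adding anti to the aryl group, should give the cis-lactone (4S,5R)-5-Ar-4-methyldihydrofuran-2(3H)-one F1.
- LiN(SiMe3)2 and MeI should methylate its enolate trans to the C4 methyl group, giving (3S,4S,5R)-5-Ar-3,4-dimethyldihydrofuran-2(3H)-one F2.
- 2-(Benzyloxy)-5-bromo-1,3-dimethoxybenzene F3 (from commercial 4-bromo-2,6-dimethoxyphenol, 2 and K2CO3) is converted with n-BuLi into [4-(benzyloxy)-3,5-dimethoxyphenyl]lithium F4.
- F4 adds to F2 to give the hemiketal (3S,4S,5R)-2,5-di-Ar-3,4-dimethyltetrahydrofuran-2-ol F5.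
- Et3SiH/BF3·OEt2 should reduce F5 through the cyclic oxocarbenium ion, and continued exposure to BF3·OEt2 should equilibrate the benzylic C2 centre to the 2,3-trans ether 18, after which step 11 follows.

Step 6. Hydrogen delivery to C5 may show poor facial selectivity, or the double bond may migrate toward C4 into conjugation with the aryl group and destroy the carbinol centre. The fallback replaces substrate control by reagent control; it sets out from 12 and returns at 13. The chiral hydride generated from NiBr2(Me-DuPhos), as the enantiomer chosen for 5S, and LiBHEt3 belongs to a catalyst class that isomerises 5-methyl-4,7-dihydro-1,3-dioxepines with high enantioface selection. Used in its matched form, the catalyst rather than the C4 substituent should dictate which face of C5 receives hydrogen. It makes no new compound (F0).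

Step 5. Acid may ionise the benzylic, allylic carbinol (racemisation or cyclodehydration to a 2,5-dihydrofuran) faster than the acetal closes. The fallback is an aprotic silyl-transfer acetalisation; it sets out from 10 and returns at 12. TMSCl/imidazole should convert 10 into the bis(trimethylsilyl) ether (1R,2Z)-1-Ar-2-methyl-1,4-bis[(trimethylsilyl)oxy]but-2-ene F6. With 3 and catalytic TMSOTf in CH2Cl2 at −78 °C (Noyori acetalisation), F6 should give 12 without any Brønsted acid.

Further compounds
F1 | step 7 | (4S,5R)-5-[4-(benzyloxy)-3,5-dimethoxyphenyl]-4-methyldihydrofuran-2(3H)-one | O=C1O[C@@H](c2cc(OC)c(OCc3ccccc3)c(OC)c2)[C@@H](C)C1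
F2 | step 7 | (3S,4S,5R)-5-[4-(benzyloxy)-3,5-dimethoxyphenyl]-3,4-dimethyldihydrofuran-2(3H)-one | O=C1O[C@@H](c2cc(OC)c(OCc3ccccc3)c(OC)c2)[C@@H](C)[C@@H]1C
F3 | step 7 | 2-(benzyloxy)-5-bromo-1,3-dimethoxybenzene | COc1cc(Br)cc(OC)c1OCc1ccccc1
F4 | step 7 | [4-(benzyloxy)-3,5-dimethoxyphenyl]lithium | COc1cc([Li])cc(OC)c1OCc1ccccc1
F5 | step 7 | (3S,4S,5R)-2,5-bis[4-(benzyloxy)-3,5-dimethoxyphenyl]-3,4-dimethyltetrahydrofuran-2-ol (anomer mixture) | COc1cc(C2(O)O[C@@H](c3cc(OC)c(OCc4ccccc4)c(OC)c3)[C@@H](C)[C@@H]2C)cc(OC)c1OCc1ccccc1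
F0 | step 6 | none | none
F6 | step 5 | (1R,2Z)-1-[4-(benzyloxy)-3,5-dimethoxyphenyl]-2-methyl-1,4-bis[(trimethylsilyl)oxy]but-2-ene | C[Si](C)(C)OC/C=C(/C)[C@@H](O[Si](C)(C)C)c1cc(OC)c(OCc2ccccc2)c(OC)c1
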